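## Retrosynthetic overview

1. The furan C–O bond is formed last, by oxidative cyclisation of a 2'-hydroxyisoflavone, followed by one global deprotection.
2. The isoflavone C3–C1' bond comes from a late Suzuki–Miyaura coupling of two halves of similar size: a 3-iodo-dihydropyranochromone (10) and a chromenyl boronate (19).
3. Iodochromone 10: resorcinol → 3,5-dimethoxyphenol → chromanone annulation (dihydropyran ring first) → peri-demethylation to tell the two oxygens apart → deoxygenation → ortho-acetylation → enaminone → iodocyclisation (γ-pyrone ring second).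
4. Boronate 19: hydroquinone → mixed MOM/TIPS diether → directed ortho-metalation/oxidation (third oxygen) → para-bromination → propargyl ether Claisen (2H-pyran ring) → borylation.
5. Ring order: dihydropyran, γ-pyrone (branch A); 2H-pyran (branch B); biaryl-type bond; furan.

Assumption: the target SMILES has no stereocentres (the molecule is achiral), so no stereocontrol is needed and none is set.

## Branch A – iodochromone 10

Step 1
Reactants: 1 resorcinol
Product: 2 1,3-dimethoxybenzene
Conditions: MeI, K2CO3, acetone, reflux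
Reagents that add atoms: iodomethane, CI
Why: Williamson O-methylation; the methyl ethers block both oxygens and give a clean substrate for C–H borylation.

Step 2
Reactants: 2 1,3-dimethoxybenzene
Product: 3 3,5-dimethoxyphenol
Conditions: [Ir(OMe)(cod)]2 (cat.), dtbpy, B2pin2, hexane, 80 °C; then Oxone, acetone/H2O, rt (one pot)
Reagents that add atoms: Oxone (potassium peroxymonosulfate), [K+].OOS(=O)(=O)[O-] (adds O; the Bpin group is transient)
Why: Sterically controlled Ir-catalysed C–H borylation goes to C-5, the only C–H not ortho to a substituent, and the aryl boronate is oxidised in situ to the phenol.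

Step 3
Reactants: 3 3,5-dimethoxyphenol; 4 3-methylbut-2-enoic acid
Product: 5 5,7-dimethoxy-2,2-dimethylchroman-4-one
Conditions: Eaton's reagent (P2O5/MsOH), 70 °C
Reagents that add atoms: none (4 is a numbered reactant)
Why: Friedel–Crafts acylation ortho to the free OH (ester/Fries pathway) then intramolecular oxa-Michael addition closes the chromanone; the two ortho positions are equivalent by symmetry.

Step 4
Reactants: 5
Product: 6 5-hydroxy-7-methoxy-2,2-dimethylchroman-4-one
Conditions: BCl3 (1.2 equiv), CH2Cl2, −78 → 0 °C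
Reagents that add atoms: none
Why: Chelation-controlled Lewis-acid demethylation cleaves only the methyl ether peri to the C-4 carbonyl, which differentiates the two ring oxygens.

Step 5
Reactants: 6
Product: 7 7-methoxy-2,2-dimethylchroman-5-ol
Conditions: ClCO2Et, Et3N, THF, 0 °C; then NaBH4, H2O/THF, 0 °C → rt
Reagents that add atoms: none
Why: Mitchell–Lai deoxygenation of an ortho-hydroxyaryl ketone: carbonate formation, ketone reduction, carbonate transfer and o-quinone-methide formation/hydride reduction give ArCH2.

Step 6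
Reactants: 7
Product: 8 1-(5-hydroxy-7-methoxy-2,2-dimethylchroman-6-yl)ethan-1-one
Conditions: AcOH, BF3·OEt2, 90 °C; aqueous NaOAc work-up
Reagents that add atoms: acetic acid, CC(=O)O (adds CH3CO)
Why: BF3-mediated Friedel–Crafts/Fries acetylation ortho to the free phenol, where the product is trapped as a BF2 chelate; the para position (C-8) cannot chelate.

Step 7
Reactants: 8
Product: 9 (E)-3-(dimethylamino)-1-(5-hydroxy-7-methoxy-2,2-dimethylchroman-6-yl)prop-2-en-1-one
Conditions: DMF-DMA, toluene, 95 °C
Reagents that add atoms: N,N-dimethylformamide dimethyl acetal, COC(OC)N(C)C (adds CH–NMe2)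
Why: Condensation of the methyl ketone with the amide acetal gives the enaminone; the chelated phenol is left free.

Step 8
Reactants: 9
Product: 10 3-iodo-5-methoxy-8,8-dimethyl-9,10-dihydro-4H,8H-pyrano[2,3-f]chromen-4-one
Conditions: I2 (2 equiv), pyridine, CHCl3, rt
Reagents that add atoms: iodine, II
Why: Gammill iodocyclisation: α-iodination of the enaminone, addition of the only free phenol and loss of Me2NH give the 3-iodochromone with the pyran fused angularly.

## Branch B – boronate 19

Step 9
Reactants: 11 hydroquinone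
Product: 12 4-(methoxymethoxy)phenol
Conditions: hydroquinone (3 equiv), NaH (1 equiv), MOMCl (1 equiv), DMF, 0 °C
Reagents that add atoms: chloromethyl methyl ether, COCCl
Why: Mono-alkylation is enforced by excess diol, which is removed by aqueous wash.

Step 10
Reactants: 12
Product: 13 triisopropyl[4-(methoxymethoxy)phenoxy]silane
Conditions: TIPSCl, imidazole, DMF, rt
Reagents that add atoms: triisopropylsilyl chloride, CC(C)[Si](Cl)(C(C)C)C(C)C
Why: Phenol silylation gives a hydroquinone with two orthogonal ethers; MOM directs lithiation and TIPS does not.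

Step 11
Reactants: 13
Product: 14 2-(methoxymethoxy)-5-[(triisopropylsilyl)oxy]phenol
Conditions: n-BuLi, TMEDA, THF, −20 → 0 °C; B(OMe)3, −78 °C → rt; then H2O2, NaHCO3, 0 °C
Reagents that add atoms: hydrogen peroxide, OO (adds O; the borate is transient)
Why: Directed ortho-metalation occurs next to OMOM only, and borylation/oxidation converts the aryllithium to the phenol.

Step 12
Reactants: 14
Product: 15 4-bromo-2-(methoxymethoxy)-5-[(triisopropylsilyl)oxy]phenol
Conditions: NBS (1.0 equiv), MeCN, −20 → 0 °C
Reagents that add atoms: N-bromosuccinimide, O=C1CCC(=O)N1Br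
Why: Electrophilic aromatic bromination goes para to the free OH; the alternative ortho site is squeezed between OH and OTIPS.

Step 13
Reactants: 15; 16 3-chloro-3-methylbut-1-yne
Product: 17 {2-bromo-4-(methoxymethoxy)-5-[(2-methylbut-3-yn-2-yl)oxy]phenoxy}triisopropylsilane
Conditions: DBU, CuCl2·2H2O (1 mol %), MeCN (dry), 0 °C → rt
Reagents that add atoms: none (16 is a numbered reactant)
Why: Cu-catalysed propargylic O-alkylation of the phenol with the tertiary propargyl chloride.

Step 14
Reactants: 17
Product: 18 {[6-bromo-8-(methoxymethoxy)-2,2-dimethyl-2H-chromen-5-yl]oxy}triisopropylsilane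
Conditions: o-xylene, 140 °C
Reagents that add atoms: none
Why: Aryl propargyl Claisen rearrangement to the only free ortho carbon, then 1,5-H shift and oxa-6π electrocyclisation give the 2H-chromene with unambiguous regiochemistry.

Step 15
Reactants: 18
Product: 19 triisopropyl{[8-(methoxymethoxy)-2,2-dimethyl-6-(4,4,5,5-tetramethyl-1,3,2-dioxaborolan-2-yl)-2H-chromen-5-yl]oxy}silane
Conditions: n-BuLi, THF, −78 °C; then i-PrOBpin, −78 °C → rt
Reagents that add atoms: 2-isopropoxy-4,4,5,5-tetramethyl-1,3,2-dioxaborolane, CC(C)OB1OC(C)(C)C(C)(C)O1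
Why: Br–Li exchange is faster than any deprotonation at −78 °C, and the bulky TIPS group resists retro-Brook migration before borate trapping.

## Coupling and endgame

Step 16
Reactants: 10 iodochromone; 19 boronate
Product: 20 5-methoxy-3-{8-(methoxymethoxy)-2,2-dimethyl-5-[(triisopropylsilyl)oxy]-2H-chromen-6-yl}-8,8-dimethyl-9,10-dihydro-4H,8H-pyrano[2,3-f]chromen-4-one
Conditions: Pd(OAc)2 (5 mol %), SPhos (10 mol %), K3PO4, dioxane/H2O (10:1), degassed, 80 °C
Reagents that add atoms: none
Why: Suzuki–Miyaura coupling of a 3-iodochromone with an aryl boronate is the standard isoflavone construction; SPhos copes with the ortho-silyloxy group.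

Step 17
Reactants: 20
Product: 21 3-[5-hydroxy-8-(methoxymethoxy)-2,2-dimethyl-2H-chromen-6-yl]-5-methoxy-8,8-dimethyl-9,10-dihydro-4H,8H-pyrano[2,3-f]chromen-4-one
Conditions: TBAF, AcOH (1 equiv), THF, 0 °C
Reagents that add atoms: none
Why: Fluoride desilylation frees only the 2'-phenol; the MOM and methyl ethers are inert, so the para oxygen stays masked.

Step 18
Reactants: 21
Product: 22 protected coumaronochromone: the target skeleton carrying OMe on the chromone oxygen peri to C=O and OMOM on the B-ring phenol
Conditions: DDQ (1.2 equiv), anhydrous 1,4-dioxane, Ar, rt → 60 °C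
Reagents that add atoms: none
Why: Oxidative cyclisation of a 2'-hydroxyisoflavone: oxa-Michael addition of the phenol to C-2, then DDQ dehydrogenation of the cyclic acetal gives the benzofuro[2,3-b]chromenone; anhydrous conditions and the MOM cap suppress quinone formation.

Step 19
Reactants: 22
Product: 23 Formosanatin D
Conditions: BCl3 (5 equiv), CH2Cl2, −78 → 0 °C; aqueous NaHCO3
Reagents that add atoms: none
Why: BCl3 cleaves the MOM acetal and, by chelation to the carbonyl, the peri methyl ether; the non-chelated cyclic ethers of both pyran rings are not cleaved at low temperature.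

## Compound list

1 | resorcinol | Oc1cccc(O)c1 | starting material
2 | 1,3-dimethoxybenzene | COc1cccc(OC)c1 | intermediate
3 | 3,5-dimethoxyphenol | COc1cc(O)cc(OC)c1 | intermediate
4 | 3-methylbut-2-enoic acid | CC(C)=CC(=O)O | starting material
5 | 5,7-dimethoxy-2,2-dimethylchroman-4-one | COc1cc(OC)c2C(=O)CC(C)(C)Oc2c1 | intermediate
6 | 5-hydroxy-7-methoxy-2,2-dimethylchroman-4-one | COc1cc(O)c2C(=O)CC(C)(C)Oc2c1 | intermediate
7 | 7-methoxy-2,2-dimethylchroman-5-ol | COc1cc(O)c2CCC(C)(C)Oc2c1 | intermediate
8 | 1-(5-hydroxy-7-methoxy-2,2-dimethylchroman-6-yl)ethan-1-one | CC(=O)c1c(O)c2CCC(C)(C)Oc2cc1OC | intermediate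
9 | (E)-3-(dimethylamino)-1-(5-hydroxy-7-methoxy-2,2-dimethylchroman-6-yl)prop-2-en-1-one | CN(C)/C=C/C(=O)c1c(O)c2CCC(C)(C)Oc2cc1OC | intermediate
10 | 3-iodo-5-methoxy-8,8-dimethyl-9,10-dihydro-4H,8H-pyrano[2,3-f]chromen-4-one | COc1cc2OC(C)(C)CCc2c2occ(I)c(=O)c12 | intermediate
11 | hydroquinone | Oc1ccc(O)cc1 | starting material
12 | 4-(methoxymethoxy)phenol | COCOc1ccc(O)cc1 | intermediate
13 | triisopropyl[4-(methoxymethoxy)phenoxy]silane | COCOc1ccc(O[Si](C(C)C)(C(C)C)C(C)C)cc1 | intermediate
14 | 2-(methoxymethoxy)-5-[(triisopropylsilyl)oxy]phenol | COCOc1ccc(O[Si](C(C)C)(C(C)C)C(C)C)cc1O | intermediate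
15 | 4-bromo-2-(methoxymethoxy)-5-[(triisopropylsilyl)oxy]phenol | COCOc1cc(Br)c(O[Si](C(C)C)(C(C)C)C(C)C)cc1O | intermediate
16 | 3-chloro-3-methylbut-1-yne | CC(C)(Cl)C#C | starting material
17 | {2-bromo-4-(methoxymethoxy)-5-[(2-methylbut-3-yn-2-yl)oxy]phenoxy}triisopropylsilane | COCOc1cc(Br)c(O[Si](C(C)C)(C(C)C)C(C)C)cc1OC(C)(C)C#C | intermediate
18 | {[6-bromo-8-(methoxymethoxy)-2,2-dimethyl-2H-chromen-5-yl]oxy}triisopropylsilane | COCOc1cc(Br)c(O[Si](C(C)C)(C(C)C)C(C)C)c2C=CC(C)(C)Oc12 | intermediate
19 | triisopropyl{[8-(methoxymethoxy)-2,2-dimethyl-6-(pinacolboryl)-2H-chromen-5-yl]oxy}silane | COCOc1cc(B2OC(C)(C)C(C)(C)O2)c(O[Si](C(C)C)(C(C)C)C(C)C)c2C=CC(C)(C)Oc12 | intermediate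
20 | Suzuki product (2'-OTIPS, 5'-OMOM, 5-OMe isoflavone) | COCOc1cc(-c2coc3c4CCC(C)(C)Oc4cc(OC)c3c2=O)c(O[Si](C(C)C)(C(C)C)C(C)C)c2C=CC(C)(C)Oc12 | intermediate
21 | 2'-hydroxyisoflavone (5'-OMOM, 5-OMe) | COCOc1cc(-c2coc3c4CCC(C)(C)Oc4cc(OC)c3c2=O)c(O)c2C=CC(C)(C)Oc12 | intermediate
22 | 5-O-methyl-5'-O-(methoxymethyl)formosanatin D | CC1(C)C=Cc2c(c(OCOC)cc3c2oc2oc4c5c(cc(OC)c4c(=O)c23)OC(C)(C)CC5)O1 | intermediate
23 | Formosanatin D (achiral) | CC1(C)C=Cc2c(c(O)cc3c2oc2oc4c5c(cc(O)c4c(=O)c23)OC(C)(C)CC5)O1 | target

## Totals and risks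

Total steps: 19 (branch A 8, branch B 7, coupling and endgame 4).
Longest linear sequence: 12 steps (steps 1–8, then 16–19).

Steps most likely to fail:

1. **Step 18 (DDQ cyclisation).** The B ring is a masked hydroquinone and could be oxidised to a quinone, and DDQ could dehydrogenate the A-ring chroman. Fallback: a redox-neutral closure. Convert 8 into the 2-(methylthio)chromone (CS2/t-BuOK, then MeI), iodinate C-3, couple with 19, and let the unmasked 2'-phenoxide displace MeS⁻ at C-2 by intramolecular addition–elimination, with no oxidant.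

2. **Step 6 (ortho-acetylation of 7).** Acylation para to the OH (C-8) or ortho/para mixtures are possible. Fallback: strictly ortho Mg-chelate formylation (MgCl2, Et3N, paraformaldehyde), then MeMgBr addition and MnO2 oxidation of the benzylic alcohol to reach 8.

3. **Step 16 (Suzuki coupling).** The hindered, electron-rich ortho-silyloxy boronate may protodeboronate, and the iodochromone may ring-open in base. Fallback: form the same C–C bond as a deoxybenzoin by Pd-catalysed α-arylation of the O-protected acetophenone 8 with bromide 18, then close the pyrone with DMF-DMA to give the isoflavone.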